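**Plan**

Labels: the butenolide ring is O1, C2 (C=O), C3 (C–CH3), C4 (C–CO2H), C5 (stereocentre). The side chain is C1'–C15' with the ketone at C14'.
Cuts, in retrosynthetic order: benzyl ester O–C; ring bond C4–C5; C5–O1 and C5–Cl (back to an aldehyde and an acyl chloride); C4–OTf (back to a C4 ketone); C3–C4 (Claisen); finally C5 and C14' are rejoined as the C=C of 1-methylcyclopentadecene.
Enabling feature: C5 is both the O-acylated carbon of the ring ester O1–C2 and the sp3 substituent on sp2 C4, and C4/C3/C2 form a masked 1,3-dicarbonyl. The ring ester can therefore be made first from an aldehyde, as a racemic α-chloroalkyl ester, and act as its own tether, while C4 carries an enol triflate held cis to C2.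
Forward: a 15-membered carbocycle is opened to the C16 keto aldehyde, and propionate plus oxalate give the C2–C4 unit. The halves are joined through O1, the only ring is closed last at C4–C5 by nickel-catalysed reductive coupling, and debenzylation ends the route.
Stereochemistry: C5 is made racemic and then set as S during ring closure by a chiral bis(oxazoline)–nickel catalyst, enantioconvergently through a planar C5 radical. The C3=C4 geometry comes from the Z enol triflate and is then locked by the ring.

Key step: step 8

Assumption: the sense of induction of the chiral ligand cannot be predicted for this substrate class. Both antipodes are available, and the one that leads to (S) is used.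

Step 1
Reactants: 1 cyclopentadecanone
Product: 2 1-methylcyclopentadecan-1-ol
Conditions: MeMgBr (1.3 equiv), THF, 0 °C to rt; sat. aq. NH4Cl
Reagents that add atoms: methylmagnesium bromide, C[Mg]Br
Why: Grignard 1,2-addition of a small nucleophile to an unhindered macrocyclic ketone is routine and creates no stereocentre.

Step 2
Reactants: 2 1-methylcyclopentadecan-1-ol
Product: 3 1-methylcyclopentadec-1-ene (E/Z mixture)
Conditions: p-TsOH·H2O (5 mol %), toluene, reflux, Dean–Stark
Reagents that add atoms: none
Why: Acid-catalysed E1 dehydration of the tertiary alcohol under equilibrating conditions favours the trisubstituted endocyclic (Zaitsev) alkene, and its E and Z forms converge on the same product in step 3.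

Step 3
Reactants: 3 1-methylcyclopentadec-1-ene
Product: 5 15-oxohexadecanal, via secondary ozonide 4 (not isolated)
Conditions: O3, CH2Cl2, −78 °C; then PPh3, −78 °C to rt
Reagents that add atoms: ozone, [O-][O+]=O
Why: Ozonolysis with reductive work-up cleaves the single C=C of the carbocycle and so reveals the C14' methyl ketone and the C5 aldehyde in one operation, already differentiated and without protecting groups.

Step 4
Reactants: 6 tert-butyl propanoate, 7 dibenzyl oxalate
Product: 9 1-benzyl 4-tert-butyl 3-methyl-2-oxobutanedioate, via lithium enolate 8 (not isolated)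
Conditions: LDA (1.05 equiv), THF, −78 °C; cannulated into 7 (1.5 equiv), THF, −78 °C; AcOH quench
Reagents that add atoms: none
Why: In this crossed Claisen condensation the preformed ester enolate attacks the non-enolisable, doubly activated oxalate, inverse addition at low temperature limits double addition, and the C3 centre that forms is irrelevant because it is enolised in step 5.

Step 5
Reactants: 9 1-benzyl 4-tert-butyl 3-methyl-2-oxobutanedioate
Product: 10 1-benzyl 4-tert-butyl (2Z)-3-methyl-2-[(trifluoromethanesulfonyl)oxy]but-2-enedioate
Conditions: LiOTf (2 equiv), Et3N (1.5 equiv), Tf2O (1.2 equiv), CH2Cl2, 0 °C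
Reagents that add atoms: trifluoromethanesulfonic anhydride, O=S(=O)(OS(=O)(=O)C(F)(F)F)C(F)(F)F
Why: In this stereoselective enol triflation of a 1,3-dicarbonyl compound, lithium chelation between the enolate oxygen on C4 and the tert-butyl ester carbonyl on C2 holds these groups cis and the two esters trans, so O-sulfonylation should give the Z isomer with the leaving group facing C2.

Step 6
Reactants: 10 Z enol triflate diester
Product: 11 (2Z)-4-(benzyloxy)-2-methyl-4-oxo-3-[(trifluoromethanesulfonyl)oxy]but-2-enoic acid
Conditions: TFA, CH2Cl2, 0 °C to rt
Reagents that add atoms: none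
Why: Acidolysis of the tert-butyl ester through the tert-butyl cation, with loss of isobutene, leaves the benzyl ester, the enol triflate and the alkene geometry untouched.

Step 7
Reactants: 11 Z triflyloxy acid, 5 15-oxohexadecanal
Product: 13 1-benzyl 4-(1-chloro-15-oxohexadecyl) (2Z)-3-methyl-2-[(trifluoromethanesulfonyl)oxy]but-2-enedioate (racemic at C5), via acyl chloride 12 (not isolated)
Conditions: (COCl)2 (1.2 equiv), DMF (cat.), CH2Cl2, 0 °C to rt, evaporate; then 5 (1.0 equiv), ZnCl2 (5 mol %), CH2Cl2, −10 °C to rt
Reagents that add atoms: oxalyl chloride, O=C(Cl)C(=O)Cl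
Why: Vilsmeier-type chlorination gives the acyl chloride, and the known ZnCl2-catalysed insertion of an aldehyde carbonyl into the acyl C–Cl bond (α-chloroalkyl ester synthesis) should be much faster at the aldehyde than at the methyl ketone, the new C5 centre being formed racemic on purpose.

Step 8
Reactants: 13 racemic α-chloroalkyl ester
Product: 14 benzyl (2S)-4-methyl-5-oxo-2-(14-oxopentadecyl)-2,5-dihydrofuran-3-carboxylate
Conditions: NiCl2(dme) (10 mol %), (3aR,3a'R,8aS,8a'S)-2,2'-(cyclopropane-1,1-diyl)bis(3a,8a-dihydro-8H-indeno[1,2-d]oxazole) or its antipode (12 mol %), Mn powder (3 equiv), NaI (0.5 equiv), DMA, 0 °C, 13 added by syringe pump (final 0.005 M); dilute aq. HCl work-up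
Reagents that add atoms: none
Why: Proposed new method: zerovalent nickel should insert into the electron-poor C4–OTf bond with retention, a monovalent nickel species then abstracts chlorine from C5 to give a planar α-acyloxyalkyl radical, this radical is caught by the alkenylnickel centre of the same molecule to give a six-membered nickelacycle (Ni, C4, C3, C2, O1, C5) at trivalent nickel, and reductive elimination forms C4–C5 while Mn returns the catalyst to the zerovalent state. The closest known reaction types are the nickel/bis(oxazoline)-catalysed enantioconvergent reductive cross-coupling of racemic secondary alkyl chlorides with alkenyl halides or triflates and the enantioconvergent nickel-catalysed couplings of racemic α-haloalkyl esters, which show that a chiral nickel centre can bind and discriminate an α-acyloxy radical; the intramolecular, lactone-forming version is what is new. The five-membered ring O1–C2–C3–C4–C5 closes by reductive elimination from the nickelacycle, so the disfavoured 5-endo-trig attack of a C5 radical on C4 is not required. C5 is the only new stereocentre and is set by the twofold-symmetric ligand during radical capture and reductive elimination, both enantiomers of 13 passing through the same radical so that all material can converge on S. The step needs differentiation of the sp2 and sp3 electrophiles (secured by the triflate/chloride pair), nickel cis to the C2 ester (secured by the Z geometry of 13), closure ahead of intermolecular coupling (secured by slow addition at high dilution), and inertness of the C14' ketone, the benzyl ester and the acidic C5–H of the product (secured by the neutral, base-free Mn/DMA medium at 0 °C).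

Step 9
Reactants: 14 benzyl ester of the target
Product: 15 (2S)-4-methyl-5-oxo-2-(14-oxopentadecyl)-2,5-dihydrofuran-3-carboxylic acid (target)
Conditions: H2 (1 atm), 10% Pd/C, EtOAc, rt, stopped after uptake of one equivalent
Reagents that add atoms: none
Why: Hydrogenolysis of the benzyl ester should be much faster than hydrogenation of the tetrasubstituted, electron-poor C3=C4 bond, is neutral so that the base-sensitive C5–H is not disturbed, and leaves the ketone alone.

**Compound list**

1 | cyclopentadecanone | O=C1CCCCCCCCCCCCCC1 | starting material
2 | 1-methylcyclopentadecan-1-ol | CC1(O)CCCCCCCCCCCCCC1 | intermediate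
3 | 1-methylcyclopentadec-1-ene (E/Z mixture) | CC1=CCCCCCCCCCCCCC1 | intermediate
4 | 1-methyl-16,17,18-trioxabicyclo[13.2.1]octadecane (secondary ozonide, not isolated) | CC12OOC(CCCCCCCCCCCCC1)O2 | intermediate
5 | 15-oxohexadecanal | CC(=O)CCCCCCCCCCCCCC=O | intermediate
6 | tert-butyl propanoate | CCC(=O)OC(C)(C)C | starting material
7 | dibenzyl oxalate | O=C(OCc1ccccc1)C(=O)OCc1ccccc1 | starting material
8 | lithium enolate of tert-butyl propanoate (not isolated) | CC=C([O-])OC(C)(C)C.[Li+] | intermediate
9 | 1-benzyl 4-tert-butyl 3-methyl-2-oxobutanedioate (racemic, enolisable) | CC(C(=O)OC(C)(C)C)C(=O)C(=O)OCc1ccccc1 | intermediate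
10 | 1-benzyl 4-tert-butyl (2Z)-3-methyl-2-[(trifluoromethanesulfonyl)oxy]but-2-enedioate | CC(C)(C)OC(=O)/C(C)=C(\OS(=O)(=O)C(F)(F)F)C(=O)OCc1ccccc1 | intermediate
11 | (2Z)-4-(benzyloxy)-2-methyl-4-oxo-3-[(trifluoromethanesulfonyl)oxy]but-2-enoic acid | OC(=O)/C(C)=C(\OS(=O)(=O)C(F)(F)F)C(=O)OCc1ccccc1 | intermediate
12 | benzyl (2Z)-4-chloro-3-methyl-4-oxo-2-[(trifluoromethanesulfonyl)oxy]but-2-enoate (not isolated) | ClC(=O)/C(C)=C(\OS(=O)(=O)C(F)(F)F)C(=O)OCc1ccccc1 | intermediate
13 | 1-benzyl 4-(1-chloro-15-oxohexadecyl) (2Z)-3-methyl-2-[(trifluoromethanesulfonyl)oxy]but-2-enedioate (racemic at the CHCl carbon) | CC(=O)CCCCCCCCCCCCCC(Cl)OC(=O)/C(C)=C(\OS(=O)(=O)C(F)(F)F)C(=O)OCc1ccccc1 | intermediate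
14 | benzyl (2S)-4-methyl-5-oxo-2-(14-oxopentadecyl)-2,5-dihydrofuran-3-carboxylate | CC(=O)CCCCCCCCCCCCC[C@@H]1OC(=O)C(C)=C1C(=O)OCc1ccccc1 | intermediate
15 | (2S)-4-methyl-5-oxo-2-(14-oxopentadecyl)-2,5-dihydrofuran-3-carboxylic acid | CC(=O)CCCCCCCCCCCCC[C@@H]1OC(=O)C(C)=C1C(=O)O | target

Total steps: 9. Longest linear sequence: 6 (steps 1, 2, 3, 7, 8, 9, or equally steps 4, 5, 6, 7, 8, 9).

**Steps most likely to fail**

Step 8 (new method). Three things may go wrong:
- The s-trans preference of the ester may keep C5 away from nickel, so that intermolecular coupling, simple reduction of the C–Cl bond or β-hydride loss overtakes ring closure.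
- The ligand may discriminate poorly between the faces of the C5 radical.
- The product may lose configuration through enolisation at C5.

The fallback uses known chemistry and sets out from 10 and 5. A catalytic asymmetric Nozaki–Hiyama–Kishi alkenylation is run with CrCl2 (10 mol %) bound to a chiral oxazoline–sulfonamide ligand, NiCl2(2,9-dimethyl-1,10-phenanthroline) (2 mol %), Mn powder, Cp2ZrCl2 and LiCl in MeCN at rt. The alkenyl species formed at divalent chromium adds to the aldehyde only, not to the ketone. This should give 1-benzyl 4-tert-butyl (2E)-2-[(1S)-1-hydroxy-15-oxohexadecyl]-3-methylbut-2-enedioate F1. TFA in CH2Cl2 then removes the tert-butyl group and closes the lactone onto the cis C2 carboxyl, which rejoins the route at 14.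

Step 7. Carbonyl insertion may be sluggish with the hindered, conjugated acyl chloride. The product may lose HCl towards an enol ester, or chloride may attack the activated enol triflate.

The fallback reverses the polarity of the ester-forming event, so that acid 11 acts as the nucleophile. It sets out from 5 and 11. Aldehyde 5 with PhSH (1 equiv) and dry HCl (CH2Cl2, −20 °C) should give 16-chloro-16-(phenylsulfanyl)hexadecan-2-one F2. The carboxylate of 11 (iPr2NEt, MeCN) then displaces the chloride of that sulfide to give the O,S-acetal ester 1-benzyl 4-[15-oxo-1-(phenylsulfanyl)hexadecyl] (2Z)-3-methyl-2-[(trifluoromethanesulfonyl)oxy]but-2-enedioate F3. Finally SO2Cl2 (CH2Cl2, −78 °C, cyclohexene as scavenger) exchanges the phenylsulfanyl group for chlorine, which rejoins the route at 13.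

Step 9. The C3=C4 bond may be over-reduced, or the allylic C5–O1 bond may undergo hydrogenolysis before debenzylation is complete.

The fallback changes the bond-breaking principle from reductive to acidolytic, so that neither site sees hydrogen. It sets out from 14. BCl3 with pentamethylbenzene as cation scavenger (CH2Cl2, −78 °C), followed by an aqueous quench, should cleave the benzyl–oxygen bond and lead directly to 15. This fallback makes no new compound (entry F0).

**Further compounds**

F1 | step 8 | 1-benzyl 4-tert-butyl (2E)-2-[(1S)-1-hydroxy-15-oxohexadecyl]-3-methylbut-2-enedioate | CC(=O)CCCCCCCCCCCCC[C@H](O)/C(C(=O)OCc1ccccc1)=C(/C)C(=O)OC(C)(C)C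
F2 | step 7 | 16-chloro-16-(phenylsulfanyl)hexadecan-2-one (racemic) | CC(=O)CCCCCCCCCCCCCC(Cl)Sc1ccccc1
F3 | step 7 | 1-benzyl 4-[15-oxo-1-(phenylsulfanyl)hexadecyl] (2Z)-3-methyl-2-[(trifluoromethanesulfonyl)oxy]but-2-enedioate (racemic) | CC(=O)CCCCCCCCCCCCCC(Sc1ccccc1)OC(=O)/C(C)=C(\OS(=O)(=O)C(F)(F)F)C(=O)OCc1ccccc1
F0 | step 9 | none | none
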